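## Retrosynthetic overview

1. Arene half: cut the aryl–acyl and aryl–prenyl bonds back to phloroglucinol 1, isobutyryl chloride 2 (giving ketone 3) and prenyl bromide 4 (giving prenylated acylphloroglucinol 5). The benzene ring is bought, not built.
2. Pyranone half (key step): cut the lactone C2–O1 bond, then C4–C5, back to pentan-3-one 6 and malonyl dichloride 7. In the forward sense the C-acylated chain 8 closes by enol O-acylation to pyranone 9; this carbon–oxygen bond closes the only ring built in the route.
3. Union: cut both bonds of the CH2 bridge. Pyranone 9, a one-carbon iminium salt and 5 are joined, through Mannich base 10 and methylidene dione 11, to the target 12.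
4. Ring order: the pyranone ring is formed in step 3, the methylene bridge in step 4; no other ring is formed.

Assumption: the target has no stereocentre and no stereogenic double bond, so it is made as the one achiral compound, in the 4-hydroxy-2-pyranone tautomer of the given SMILES.

## Route

Step 1
Reactants: 1 phloroglucinol (benzene-1,3,5-triol, anhydrous); 2 isobutyryl chloride (2-methylpropanoyl chloride)
Product: 3 2-methyl-1-(2,4,6-trihydroxyphenyl)propan-1-one
Conditions: AlCl3 (3.5 equiv), PhNO2, rt → 70 °C, 3 h; ice/dilute aq HCl
Reagents that add atoms: none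
Why: Friedel–Crafts C-acylation of the strongly activated, threefold-symmetric triol stops cleanly at the mono-ketone because the first acyl group (chelated to aluminium) deactivates the ring; no stereocentre is formed.

Step 2
Reactants: 3 2-methyl-1-(2,4,6-trihydroxyphenyl)propan-1-one; 4 prenyl bromide (1-bromo-3-methylbut-2-ene)
Product: 5 2-methyl-1-[2,4,6-trihydroxy-3-(3-methylbut-2-en-1-yl)phenyl]propan-1-one
Conditions: 4 (0.95 equiv), 10% aq KOH, 0 °C, 2 h; dilute aq HCl to pH 3
Reagents that add atoms: none
Why: Phenoxide C-alkylation (SN2 at the primary allylic bromide) in water, where hydrogen bonding to the phenoxide oxygens favours attack through carbon; the two free ring positions of 3 are equivalent, so a single mono-prenyl regioisomer forms, and slightly substoichiometric bromide limits diprenylation; no stereocentre is formed.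

Step 3
Reactants: 6 pentan-3-one; 7 malonyl dichloride (propanedioyl dichloride)
Product: 9 6-ethyl-4-hydroxy-5-methyl-2H-pyran-2-one, via 4-methyl-3,5-dioxoheptanoyl chloride 8 (not isolated)
Conditions: 6 (1.5 equiv), MgBr2·OEt2 (2.5 equiv), DIPEA (N,N-diisopropylethylamine, 3.5 equiv), CH2Cl2, 0 °C, 15 min; 7 (1.0 equiv) added over 1 h at −40 °C; rt, 2 h; dilute aq HCl
Reagents that add atoms: none
Why: Proposed new method: direct [3+3] annulation of a free dialkyl ketone with malonyl dichloride under soft enolization – MgBr2 binds the carbonyl of 6 so that DIPEA enolizes it reversibly, the magnesium-bound enolate is C-acylated by one acyl chloride end of 7 to give the chelated 1,3-diketonate 8, and its enolate oxygen then attacks the second acyl chloride in a 6-exo ring closure that forms the lactone C2–O1 bond, tautomerization giving the 4-hydroxy-2-pyranone, which stays in the flask as an unreactive magnesium salt (6 is symmetric, so there is no regiochemical issue and no stereocentre); the closest known reaction types are the MgBr2·OEt2/amine soft-enolization C-acylation of ketones by acid chlorides to 1,3-diketones and the base-free annulation of preformed silyl enol ethers by malonyl dichloride, neither of which has been shown as a one-pot pyranone synthesis from the free ketone.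

Step 4
Reactants: 9 6-ethyl-4-hydroxy-5-methyl-2H-pyran-2-one; 5 2-methyl-1-[2,4,6-trihydroxy-3-(3-methylbut-2-en-1-yl)phenyl]propan-1-one
Product: 12 3-{[2,4,6-trihydroxy-3-(2-methylpropanoyl)-5-(3-methylbut-2-en-1-yl)phenyl]methyl}-6-ethyl-4-hydroxy-5-methyl-2H-pyran-2-one, via 3-[(dimethylamino)methyl]-6-ethyl-4-hydroxy-5-methylpyran-2-one 10 (not isolated), via 6-ethyl-5-methyl-3-methylidenepyran-2,4-dione 11 (not isolated)
Conditions: 9, Eschenmoser's salt (1.05 equiv), MeCN, rt, 1 h; then 5 (1.0 equiv), rt → 40 °C, 4 h
Reagents that add atoms: Eschenmoser's salt (N,N-dimethylmethylideneammonium iodide), C=[N+](C)C.[I-]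
Why: Mannich aminomethylation of the nucleophilic pyranone C3 gives 10, loss of dimethylamine gives the vinylogous quinone-methide acceptor 11, and the single free, doubly hydroxyl-flanked ring carbon of 5 adds to it in a Friedel–Crafts-type Michael reaction (three-component Mannich–Michael, carba-Betti, sequence); no stereocentre is formed and the prenyl alkene is untouched under these nearly neutral conditions.

## Compound list

1 | phloroglucinol (benzene-1,3,5-triol) | Oc1cc(O)cc(O)c1 | starting material
2 | isobutyryl chloride (2-methylpropanoyl chloride) | CC(C)C(Cl)=O | starting material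
3 | 2-methyl-1-(2,4,6-trihydroxyphenyl)propan-1-one | CC(C)C(=O)c1c(O)cc(O)cc1O | intermediate
4 | prenyl bromide (1-bromo-3-methylbut-2-ene) | CC(C)=CCBr | starting material
5 | 2-methyl-1-[2,4,6-trihydroxy-3-(3-methylbut-2-en-1-yl)phenyl]propan-1-one | CC(C)C(=O)c1c(O)cc(O)c(CC=C(C)C)c1O | intermediate
6 | pentan-3-one | CCC(=O)CC | starting material
7 | malonyl dichloride (propanedioyl dichloride) | O=C(Cl)CC(Cl)=O | starting material
8 | 4-methyl-3,5-dioxoheptanoyl chloride (present as its magnesium chelate; C4 is enolized, no defined configuration) | CCC(=O)C(C)C(=O)CC(Cl)=O | intermediate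
9 | 6-ethyl-4-hydroxy-5-methyl-2H-pyran-2-one | CCc1oc(=O)cc(O)c1C | intermediate
10 | 3-[(dimethylamino)methyl]-6-ethyl-4-hydroxy-5-methyl-2H-pyran-2-one | CCc1oc(=O)c(CN(C)C)c(O)c1C | intermediate
11 | 6-ethyl-5-methyl-3-methylidene-2H-pyran-2,4(3H)-dione | CCC1=C(C)C(=O)C(=C)C(=O)O1 | intermediate
12 | 3-{[2,4,6-trihydroxy-3-(2-methylpropanoyl)-5-(3-methylbut-2-en-1-yl)phenyl]methyl}-6-ethyl-4-hydroxy-5-methyl-2H-pyran-2-one (achiral) | CCc1oc(=O)c(Cc2c(O)c(CC=C(C)C)c(O)c(C(=O)C(C)C)c2O)c(O)c1C | target

## Step count and risks

Total step count: 4.
Longest linear sequence: 3 steps (1 → 3 → 5 → 12); the pyranone branch is 2 steps (6 → 9 → 12).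

The three steps most likely to fail:

**Step 3 (proposed new annulation).** The amine can deprotonate 7 to ketene-type species that self-condense, and the product salt can be acylated a second time by 7. The fallback uses known chemistry and sets out from 6. Pentan-3-one is silylated (Me3SiCl, Et3N, DMF, 80 °C) and distilled to give the neutral silyl enol ether (Z)-3-(trimethylsilyloxy)pent-2-ene F1; any E isomer gives the same product. F1 is then treated with 7 in Et2O at −78 °C → rt with no base or metal present. This established silyl enol ether/malonyl dichloride annulation closes the same lactone C–O bond and comes back to the route at 9.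

**Step 2 (C-prenylation).** Di-C-prenylation, geminal prenylation and O-prenylation compete, so 35–45% of 5 with recovered 3 is realistic. The fallback sets out from 3 and installs the prenyl group through oxygen.
- The most acidic, non-chelated 4-hydroxyl is O-alkylated with 3-chloro-3-methylbut-1-yne (CuCl2·2H2O cat., DBU, MeCN, 0 °C) to give the aryl propargyl ether 1-[2,6-dihydroxy-4-(2-methylbut-3-yn-2-yloxy)phenyl]-2-methylpropan-1-one F2.
- Semihydrogenation (H2, Pd/CaCO3 poisoned with Pb(OAc)2, quinoline, EtOAc) gives the 1,1-dimethylallyl ether 1-[2,6-dihydroxy-4-(2-methylbut-3-en-2-yloxy)phenyl]-2-methylpropan-1-one F3.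
- Aromatic Claisen rearrangement ([3,3], toluene, 110 °C) transfers the allyl unit to either of the two equivalent ortho carbons with allylic inversion, which delivers the linear prenyl group and comes back to the route at 5.

**Step 4 (methylene bridging).** Retro-Mannich scrambling can give the symmetric bis-pyranone and bis-arene methanes, and the ortho-prenylphenol can cyclize to a chroman if the medium turns acidic. The fallback sets out from 5 and puts the bridge carbon on the arene first.
- Vilsmeier–Haack formylation (POCl3, DMF, EtOAc, 0 °C → rt; aq NaOAc) at the only free ring position gives 2,4,6-trihydroxy-3-(2-methylpropanoyl)-5-(3-methylbut-2-en-1-yl)benzaldehyde F4.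
- Three-component reductive alkylation of F4 with 9 and Hantzsch ester (diethyl 2,6-dimethyl-1,4-dihydropyridine-3,5-dicarboxylate; (S)-proline cat., CH2Cl2/EtOH, rt) proceeds by Knoevenagel condensation and transfer hydrogenation of the alkylidene. With no free one-carbon electrophile present, symmetric dimers cannot form, and the sequence comes back to the route at 12.

## Further compounds

F1 | step 3 | (Z)-3-(trimethylsilyloxy)pent-2-ene | C/C=C(\O[Si](C)(C)C)CC
F2 | step 2 | 1-[2,6-dihydroxy-4-(2-methylbut-3-yn-2-yloxy)phenyl]-2-methylpropan-1-one | CC(C)C(=O)c1c(O)cc(OC(C)(C)C#C)cc1O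
F3 | step 2 | 1-[2,6-dihydroxy-4-(2-methylbut-3-en-2-yloxy)phenyl]-2-methylpropan-1-one | CC(C)C(=O)c1c(O)cc(OC(C)(C)C=C)cc1O
F4 | step 4 | 2,4,6-trihydroxy-3-(2-methylpropanoyl)-5-(3-methylbut-2-en-1-yl)benzaldehyde | CC(C)C(=O)c1c(O)c(C=O)c(O)c(CC=C(C)C)c1O
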